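**Plan**

- The target is a flavonol with no stereocentre, so nothing stereochemical has to be set. Its rings are A (phloroglucinol-type), C (pyranone) and B (4-methoxyphenyl).
- Retrosynthesis: ring C is cut at O1–C2 (cyclodehydration) and C3–C2 (aroylation by 4-methoxybenzoyl chloride), then C4–C4a (aryllithium acylation). Ring A is then cut at C7–O7 and C8–C1'' together.
- Enabling feature: on ring A the oxygen-bearing C7 and the carbon carrying the quaternary side chain, C8, are neighbours, and C8 is flanked on its other side by the oxygen-bearing C8a. A C7–C8 aryne polarised by that oxygen can take an ether oxygen at C7 and the allyl carbon at C8.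
- Forward: ring A is bought as 5-methoxyresorcinol and converted into an ortho-silylaryl triflate. The aryne step installs the benzyl-protected O7 and the 1,1-dimethylallyl group. C4a is then acylated, ring C is closed last with ring B arriving on the aroyl chloride, and one step removes all protecting groups.

Key step: step 6

Remark: ring A atoms are named by flavone numbering (C4a, C5 to C8, C8a) from the aryne stage on. 2-(Benzyloxy)-N-methoxy-N-methylacetamide is taken as a catalogue reagent.

**Route**

Step 1
Reactants: 1 5-methoxyresorcinol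
Product: 2 3-methoxy-5-(methoxymethoxy)phenol
Conditions: NaH (1.0 equiv), MOMCl (1.0 equiv), DMF, 0 °C
Reagents that add atoms: chloromethyl methyl ether, COCCl
Why: Williamson-type O-alkylation of the monophenoxide of a symmetric diol with one equivalent of electrophile should give the mono-ether as the main product, beside separable diether and recoverable diol.

Step 2
Reactants: 2 3-methoxy-5-(methoxymethoxy)phenol
Product: 3 3-methoxy-5-(methoxymethoxy)phenyl N-isopropylcarbamate
Conditions: i-PrNCO, Et3N (cat.), CH2Cl2, rt
Reagents that add atoms: isopropyl isocyanate, CC(C)N=C=O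
Why: Base-catalysed addition of a phenol to an isocyanate gives the N-monoalkyl carbamate, which is a strong director for metalation and can later be removed under mild base.

Step 3
Reactants: 3 3-methoxy-5-(methoxymethoxy)phenyl N-isopropylcarbamate
Product: 7 5-methoxy-3-(methoxymethoxy)-2-(trimethylsilyl)phenyl N-isopropylcarbamate, via N-silyl carbamate 4 (not isolated), via ortho-lithiated N-silyl carbamate 5 (not isolated), via C-silyl N-silyl carbamate 6 (not isolated)
Conditions: Me3SiOTf, TMEDA, Et2O, 0 °C to rt; n-BuLi, TMEDA, −78 °C; Me3SiCl, −78 °C to rt; aq. NH4Cl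
Reagents that add atoms: chlorotrimethylsilane, C[Si](C)(C)Cl
Why: Directed ortho-metalation: after in situ N-silylation, the carbamate and the MOM ether, the two strongest oxygen directors on the ring, should together steer n-BuLi to the carbon between them rather than to the carbon between carbamate and methoxy; Me3SiCl traps the aryllithium and the N-silyl group is lost on aqueous work-up.

Step 4
Reactants: 7 5-methoxy-3-(methoxymethoxy)-2-(trimethylsilyl)phenyl N-isopropylcarbamate
Product: 9 5-methoxy-3-(methoxymethoxy)-2-(trimethylsilyl)phenyl trifluoromethanesulfonate, via silyl phenol 8 (not isolated)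
Conditions: Et2NH, DBU, MeCN, 40 °C; then PhNTf2, rt
Reagents that add atoms: N-phenylbis(trifluoromethanesulfonimide), O=S(=O)(N(c1ccccc1)S(=O)(=O)C(F)(F)F)C(F)(F)F
Why: E1cB cleavage of the N–H carbamate by DBU, with the isocyanate trapped by Et2NH as a urea, frees the phenoxide, which is triflated in the same pot; this is the standard closing sequence for ortho-silylaryl triflates and leaves the MOM ether and the C–Si bond untouched.

Step 5
Reactants: 10 benzyl alcohol, 11 prenyl bromide
Product: 12 benzyl 3-methylbut-2-en-1-yl ether
Conditions: NaH, THF, 0 °C; then 11, Bu4NI (cat.), rt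
Reagents that add atoms: none
Why: Williamson ether synthesis, an SN2 reaction of a primary alkoxide with a reactive primary allylic bromide.

Step 6
Reactants: 9 5-methoxy-3-(methoxymethoxy)-2-(trimethylsilyl)phenyl trifluoromethanesulfonate, 12 benzyl 3-methylbut-2-en-1-yl ether
Product: 15 1-(benzyloxy)-5-methoxy-3-(methoxymethoxy)-2-(2-methylbut-3-en-2-yl)benzene, via aryne 13 (not isolated), via oxonium aryl anion zwitterion 14 (not isolated)
Conditions: CsF, 18-crown-6, 12 (8 equiv), PhMe, 60 °C, slow addition of 9
Reagents that add atoms: none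
Why: Proposed new method: fluoride attack on silicon expels triflate and releases the C7–C8 aryne 13, whose triple bond is distorted by the inductively withdrawing OMOM group on C8a so that C7 is the electrophilic end and negative charge builds at C8; the ether oxygen of 12 should therefore add at C7 to give the aryl(benzyl)(prenyl)oxonium aryl anion zwitterion 14. In 14 the C8 carbanion and the CMe2 end of the O-prenyl group are the termini of a six-atom array (C8, C7, O, CH2, CH, CMe2), so a charge-accelerated [3,3] shift through a chair should form C8–C1'' with allylic inversion and cancel both charges. The closest known reaction types are the aryne aza-Claisen reaction of tertiary allylamines and the capture of arynes by allyl thioethers and by cyclic ethers; a dialkyl ether is a weaker donor, which is why 12 is used in large excess in a non-nucleophilic aprotic medium with slow release of the aryne. No ring closes and no stereocentre forms. The step needs regioselectivity (oxygen to C7, not C8), which the alkoxy group on C8a secures, and chemoselectivity for O-addition and [3,3] shift over the ene reaction of the prenyl alkene, over 1,4-proton transfer from the benzylic CH2 to an oxonium ylide and over protonation of the aryl anion; the high ether concentration, the six-membered geometry and the absence of proton donors are meant to favour the desired path.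

Step 7
Reactants: 15 1-(benzyloxy)-5-methoxy-3-(methoxymethoxy)-2-(2-methylbut-3-en-2-yl)benzene, 16 2-(benzyloxy)-N-methoxy-N-methylacetamide
Product: 19 2-(benzyloxy)-1-[4-(benzyloxy)-6-methoxy-2-(methoxymethoxy)-3-(2-methylbut-3-en-2-yl)phenyl]ethan-1-one, via aryllithium 17 (not isolated), via lithium hemiaminal adduct 18 (not isolated)
Conditions: n-BuLi, TMEDA, THF, 0 °C; then 16, −78 to 0 °C; H2O
Reagents that add atoms: none
Why: Directed ortho-metalation followed by Weinreb ketone synthesis: the MOM ether, turned toward C4a by the neighbouring tert-alkyl group, and the methoxy group should together direct n-BuLi to C4a, and the chelated tetrahedral adduct prevents over-addition.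

Step 8
Reactants: 19 2-(benzyloxy)-1-[4-(benzyloxy)-6-methoxy-2-(methoxymethoxy)-3-(2-methylbut-3-en-2-yl)phenyl]ethan-1-one
Product: 20 2-(benzyloxy)-1-[4-(benzyloxy)-2-hydroxy-6-methoxy-3-(2-methylbut-3-en-2-yl)phenyl]ethan-1-one
Conditions: HCl (2 M aq.), MeOH, 40 °C
Reagents that add atoms: none
Why: Acid-catalysed acetal methanolysis removes the phenolic MOM ether, helped by hydrogen bonding of the freed phenol to the ketone, while the benzyl and methyl ethers are inert and the monosubstituted alkene would have to protonate to a secondary cation.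

Step 9
Reactants: 20 2-(benzyloxy)-1-[4-(benzyloxy)-2-hydroxy-6-methoxy-3-(2-methylbut-3-en-2-yl)phenyl]ethan-1-one, 21 4-methoxybenzoyl chloride
Product: 22 2-(benzyloxy)-1-[4-(benzyloxy)-2-hydroxy-6-methoxy-3-(2-methylbut-3-en-2-yl)phenyl]-3-(4-methoxyphenyl)propane-1,3-dione
Conditions: LiN(SiMe3)2 (3.5 equiv), THF, −78 °C; 21, −78 °C to rt; then 1 M HCl, 0 °C
Reagents that add atoms: none
Why: One-pot dianion form of the Baker–Venkataraman synthesis: excess amide base forms the phenoxide enolate, which is aroylated at the enolate carbon to give the 1,3-diketone without having to acylate the hindered phenol first.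

Step 10
Reactants: 22 2-(benzyloxy)-1-[4-(benzyloxy)-2-hydroxy-6-methoxy-3-(2-methylbut-3-en-2-yl)phenyl]-3-(4-methoxyphenyl)propane-1,3-dione
Product: 23 3,7-bis(benzyloxy)-5-methoxy-2-(4-methoxyphenyl)-8-(2-methylbut-3-en-2-yl)-4H-chromen-4-one
Conditions: TsOH·H2O (cat.), PhMe, 80 °C
Reagents that add atoms: none
Why: Acid-catalysed cyclodehydration, the closing step of the Baker–Venkataraman flavone synthesis: the C8a phenol adds to the aroyl carbonyl and loss of water gives ring C; only O1 can close the ring because O5 is a methyl ether, and no free phenol remains next to the alkene.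

Step 11
Reactants: 23 3,7-bis(benzyloxy)-5-methoxy-2-(4-methoxyphenyl)-8-(2-methylbut-3-en-2-yl)-4H-chromen-4-one
Product: 24 3,5,7-trihydroxy-2-(4-methoxyphenyl)-8-(2-methylbut-3-en-2-yl)-4H-chromen-4-one
Conditions: BCl3, C6HMe5, CH2Cl2, −78 to 0 °C; then MeOH, aq. NaHCO3
Reagents that add atoms: none
Why: Lewis-acid ether cleavage: BCl3 with pentamethylbenzene as a non-basic benzyl cation scavenger cleaves both benzyl ethers in the cold, and on warming the BCl3 chelated between the C4 carbonyl and O5 removes the peri methyl ether, while the unchelated 4'-methoxy group should stay.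

**Compound list**

1 | 5-methoxyresorcinol (5-methoxybenzene-1,3-diol) | COc1cc(O)cc(O)c1 | starting material
2 | 3-methoxy-5-(methoxymethoxy)phenol | COCOc1cc(OC)cc(O)c1 | intermediate
3 | 3-methoxy-5-(methoxymethoxy)phenyl N-isopropylcarbamate | COCOc1cc(OC)cc(OC(=O)NC(C)C)c1 | intermediate
4 | 3-methoxy-5-(methoxymethoxy)phenyl N-isopropyl-N-(trimethylsilyl)carbamate | COCOc1cc(OC)cc(OC(=O)N(C(C)C)[Si](C)(C)C)c1 | intermediate (not isolated)
5 | 2-lithio-5-methoxy-3-(methoxymethoxy)phenyl N-isopropyl-N-(trimethylsilyl)carbamate (lithium between carbamate and MOM ether) | [Li]c1c(OCOC)cc(OC)cc1OC(=O)N(C(C)C)[Si](C)(C)C | intermediate (not isolated)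
6 | 5-methoxy-3-(methoxymethoxy)-2-(trimethylsilyl)phenyl N-isopropyl-N-(trimethylsilyl)carbamate | COCOc1cc(OC)cc(OC(=O)N(C(C)C)[Si](C)(C)C)c1[Si](C)(C)C | intermediate (not isolated)
7 | 5-methoxy-3-(methoxymethoxy)-2-(trimethylsilyl)phenyl N-isopropylcarbamate | COCOc1cc(OC)cc(OC(=O)NC(C)C)c1[Si](C)(C)C | intermediate
8 | 5-methoxy-3-(methoxymethoxy)-2-(trimethylsilyl)phenol | COCOc1cc(OC)cc(O)c1[Si](C)(C)C | intermediate (not isolated)
9 | 5-methoxy-3-(methoxymethoxy)-2-(trimethylsilyl)phenyl trifluoromethanesulfonate | COCOc1cc(OC)cc(OS(=O)(=O)C(F)(F)F)c1[Si](C)(C)C | intermediate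
10 | benzyl alcohol | OCc1ccccc1 | starting material
11 | prenyl bromide (1-bromo-3-methylbut-2-ene) | CC(C)=CCBr | starting material
12 | benzyl 3-methylbut-2-en-1-yl ether | CC(C)=CCOCc1ccccc1 | intermediate
13 | 5-methoxy-3-(methoxymethoxy)benzyne (1,2-didehydrobenzene; the C7–C8 aryne) | COCOC1=CC(OC)=CC#C1 | intermediate (not isolated)
14 | benzyl[3-methoxy-5-(methoxymethoxy)phenyl](3-methylbut-2-en-1-yl)oxonium-6-ide (aryl anion next to the OMOM carbon) | COCOc1cc(OC)cc([O+](CC=C(C)C)Cc2ccccc2)[c-]1 | intermediate (not isolated)
15 | 1-(benzyloxy)-5-methoxy-3-(methoxymethoxy)-2-(2-methylbut-3-en-2-yl)benzene | C=CC(C)(C)c1c(OCOC)cc(OC)cc1OCc1ccccc1 | intermediate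
16 | 2-(benzyloxy)-N-methoxy-N-methylacetamide | CON(C)C(=O)COCc1ccccc1 | starting material
17 | [4-(benzyloxy)-6-methoxy-2-(methoxymethoxy)-3-(2-methylbut-3-en-2-yl)phenyl]lithium | C=CC(C)(C)c1c(OCOC)c([Li])c(OC)cc1OCc1ccccc1 | intermediate (not isolated)
18 | lithium 2-(benzyloxy)-1-[4-(benzyloxy)-6-methoxy-2-(methoxymethoxy)-3-(2-methylbut-3-en-2-yl)phenyl]-1-[methoxy(methyl)amino]ethan-1-olate (racemic) | C=CC(C)(C)c1c(OCOC)c(C(O[Li])(COCc2ccccc2)N(C)OC)c(OC)cc1OCc1ccccc1 | intermediate (not isolated)
19 | 2-(benzyloxy)-1-[4-(benzyloxy)-6-methoxy-2-(methoxymethoxy)-3-(2-methylbut-3-en-2-yl)phenyl]ethan-1-one | C=CC(C)(C)c1c(OCOC)c(C(=O)COCc2ccccc2)c(OC)cc1OCc1ccccc1 | intermediate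
20 | 2-(benzyloxy)-1-[4-(benzyloxy)-2-hydroxy-6-methoxy-3-(2-methylbut-3-en-2-yl)phenyl]ethan-1-one | C=CC(C)(C)c1c(O)c(C(=O)COCc2ccccc2)c(OC)cc1OCc1ccccc1 | intermediate
21 | 4-methoxybenzoyl chloride | COc1ccc(C(=O)Cl)cc1 | starting material
22 | 2-(benzyloxy)-1-[4-(benzyloxy)-2-hydroxy-6-methoxy-3-(2-methylbut-3-en-2-yl)phenyl]-3-(4-methoxyphenyl)propane-1,3-dione (racemic, enolisable) | C=CC(C)(C)c1c(O)c(C(=O)C(OCc2ccccc2)C(=O)c2ccc(OC)cc2)c(OC)cc1OCc1ccccc1 | intermediate
23 | 3,7-bis(benzyloxy)-5-methoxy-2-(4-methoxyphenyl)-8-(2-methylbut-3-en-2-yl)-4H-chromen-4-one | C=CC(C)(C)c1c(OCc2ccccc2)cc(OC)c2c(=O)c(OCc3ccccc3)c(-c3ccc(OC)cc3)oc12 | intermediate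
24 | 3,5,7-trihydroxy-2-(4-methoxyphenyl)-8-(2-methylbut-3-en-2-yl)-4H-chromen-4-one | C=CC(C)(C)c1c(O)cc(O)c2c(=O)c(O)c(-c3ccc(OC)cc3)oc12 | target

**Count**

Total steps: 11. Longest linear sequence: 10 steps (steps 1 to 4 and 6 to 11, from 1 to 24); step 5 is a one-step side branch.

**Steps most likely to fail**

1. Step 6 (the proposed new method).
   - What may go wrong: capture of the aryne by the weakly basic ether oxygen may be too slow, so that the aryne is used up by ene reaction or [2+2] addition at the prenyl alkene or by self-condensation. Within the zwitterion, benzylic proton transfer to an oxonium ylide (then a [2,3] or [1,2] shift) or loss of a benzyl or prenyl cation may outrun the [3,3] shift.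
   - Fallback (aromatic Claisen rearrangement, known chemistry): it sets out from phenol 2 and comes back at 15. O-Prenylation of 2 with 11 (K2CO3, acetone) should give the aryl prenyl ether 1-methoxy-3-(methoxymethoxy)-5-[(3-methylbut-2-en-1-yl)oxy]benzene F1. Heating F1 in N,N-diethylaniline at about 190 °C should shift the prenyl group with allylic inversion to an ortho carbon and give 5-methoxy-3-(methoxymethoxy)-2-(2-methylbut-3-en-2-yl)phenol F2. O-Benzylation of F2 (BnBr, K2CO3, DMF) then gives 15.
   - Cost: the rearrangement is not directed between the two ortho carbons, so the isomer with the side chain between OH and OMe has to be removed by chromatography.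

2. Step 7.
   - What may go wrong: lithiation may be unselective between C4a and C6, or may take place at a benzylic CH2 and be followed by Wittig rearrangement. The crowded aryllithium may also deprotonate the amide instead of adding to it.
   - Fallback (phenol-directed formylation in place of ether-directed lithiation): it sets out from 15 and comes back at 20. Acid methanolysis of the MOM ether of 15 (HCl, MeOH) should give 3-(benzyloxy)-5-methoxy-2-(2-methylbut-3-en-2-yl)phenol F3. Magnesium-mediated ortho-formylation (MgCl2, Et3N, paraformaldehyde, MeCN, reflux) can only reach C4a, the single free ortho position of this phenol, and should give 4-(benzyloxy)-2-hydroxy-6-methoxy-3-(2-methylbut-3-en-2-yl)benzaldehyde F4. Addition of benzyloxymethyllithium (from (benzyloxymethyl)tributylstannane and n-BuLi, THF, −78 °C, two equivalents) should give 2-(benzyloxy)-1-[4-(benzyloxy)-2-hydroxy-6-methoxy-3-(2-methylbut-3-en-2-yl)phenyl]ethan-1-ol F5 as a racemate. Oxidation of the benzylic alcohol of F5 with MnO2 in CH2Cl2 then gives 20.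

3. Step 11.
   - What may go wrong: during the warm phase needed for the methyl ether, the terminal alkene may be protonated or hydrochlorinated by BCl3 and HCl, followed by closure of O7 onto the side chain or cationic rearrangement. If the mixture is kept cold, demethylation may stay incomplete.
   - Fallback (staged unveiling by two different mechanisms, so that no strong Lewis acid is warmed in the presence of the alkene): it sets out from 23 and comes back at 24. BCl3 with pentamethylbenzene in CH2Cl2, held at −78 °C and quenched cold, should remove only the two benzyl ethers and give 3,7-dihydroxy-5-methoxy-2-(4-methoxyphenyl)-8-(2-methylbut-3-en-2-yl)-4H-chromen-4-one F6. MgI2·OEt2 in THF and toluene at 60 to 80 °C then cleaves the methyl ether of F6 by iodide attack on the magnesium-chelated peri ether and gives 24.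

**Further compounds**

F1 | step 6 | 1-methoxy-3-(methoxymethoxy)-5-[(3-methylbut-2-en-1-yl)oxy]benzene | COCOc1cc(OC)cc(OCC=C(C)C)c1
F2 | step 6 | 5-methoxy-3-(methoxymethoxy)-2-(2-methylbut-3-en-2-yl)phenol | C=CC(C)(C)c1c(O)cc(OC)cc1OCOC
F3 | step 7 | 3-(benzyloxy)-5-methoxy-2-(2-methylbut-3-en-2-yl)phenol | C=CC(C)(C)c1c(O)cc(OC)cc1OCc1ccccc1
F4 | step 7 | 4-(benzyloxy)-2-hydroxy-6-methoxy-3-(2-methylbut-3-en-2-yl)benzaldehyde | C=CC(C)(C)c1c(O)c(C=O)c(OC)cc1OCc1ccccc1
F5 | step 7 | 2-(benzyloxy)-1-[4-(benzyloxy)-2-hydroxy-6-methoxy-3-(2-methylbut-3-en-2-yl)phenyl]ethan-1-ol (racemic) | C=CC(C)(C)c1c(O)c(C(O)COCc2ccccc2)c(OC)cc1OCc1ccccc1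
F6 | step 11 | 3,7-dihydroxy-5-methoxy-2-(4-methoxyphenyl)-8-(2-methylbut-3-en-2-yl)-4H-chromen-4-one | C=CC(C)(C)c1c(O)cc(OC)c2c(=O)c(O)c(-c3ccc(OC)cc3)oc12
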